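**Plan**
Retrosynthesis: remove the silyl group from the 4'-oxygen, return the C8 prenyl group to O5 (para-Claisen–Cope), cut the C6–acyl bond (arylzinc + acid chloride), then cut the pyran at C3=C4 and O1–C2.
Enabling feature: C4 of the pyran sits on C4a, the one carbon of ring A flanked by two oxygens (O1 on C8a, OH on C5) and para to the methoxy carbon C7. With C4 as a formyl carbon, this is the mirror-symmetric 2,6-dihydroxy-4-methoxybenzaldehyde, a salicylaldehyde from either side.
Forward: formyl-controlled 4-O-methylation of phloroglucinaldehyde; pyran ring by a borono-Mannich / ortho-quinone methide / oxa-6π cascade; C6 acylation by directed metalation between OMOM and OMe; 5-O-prenylation and [3,3]/[3,3] relay to C8; desilylation.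
Stereochemistry: the target has no stereocentre; the cis C3=C4 alkene is fixed by the six-membered ring.

Key step: step 2

**Step 1**
Reactants: 1 2,4,6-trihydroxybenzaldehyde
Product: 2 2,6-dihydroxy-4-methoxybenzaldehyde
Conditions: MeI (1.05 equiv), K2CO3 (1.0 equiv), acetone, 0 °C → rt
Reagents that add atoms: methyl iodide, CI
Why: Williamson methylation with one equivalent of weak base should select the 4-hydroxyl, the most acidic one (para to the formyl group) and the only one not deactivated by hydrogen bonding to the carbonyl oxygen.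

**Step 2**
Reactants: 2 2,6-dihydroxy-4-methoxybenzaldehyde; 3 (2-methylprop-1-en-1-yl)boronic acid (1.3 equiv)
Product: 6 7-methoxy-2,2-dimethyl-2H-chromen-5-ol, via allylic amine 4 (not isolated), via ortho-quinone methide 5 (not isolated)
Conditions: Bn2NH (0.4 equiv), 1,4-dioxane, 90 °C, N2
Reagents that add atoms: none
Why: Dibenzylamine condenses with the formyl group of 2 to an iminium/hemiaminal, a flanking phenol binds 3 as a tetracoordinate boronate, and the 2-methylpropenyl group is delivered intramolecularly to the iminium carbon (C4–C3 bond, allylic amine 4); at 90 °C the electron-rich phenol expels the amine to give ortho-quinone methide 5, whose 1-oxatriene closes with O1–C2 bond formation and rearomatises ring A. The closest known reaction type is the amine-catalysed Petasis borono-Mannich condensation of salicylaldehydes with alkenylboronic acids to 2H-chromenes. The only ring closed is the pyran, by a thermal disrotatory oxa-6π electrocyclisation, so the gem-dimethyl carbon is bonded to oxygen without a cationic intermediate. No stereocentre survives: the nitrogen-bearing carbon of 4 becomes sp2 C4 and C2 carries two methyl groups. The step needs C-alkenylation at the formyl carbon only and a single direction of ring closure; the ortho-hydroxyl makes the transfer intramolecular, and because the two hydroxyls of 2 are related by the mirror plane through C1 and C4, closure from either oxygen and from either geometry of the exocyclic alkene of 5 gives the same chromenol 6. The methoxy group para to the formyl carbon ends at C7 by construction.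

**Step 3**
Reactants: 6 7-methoxy-2,2-dimethyl-2H-chromen-5-ol
Product: 7 7-methoxy-5-(methoxymethoxy)-2,2-dimethyl-2H-chromene
Conditions: NaH (1.2 equiv), MOMCl (1.2 equiv), THF, 0 °C → rt
Reagents that add atoms: chloromethyl methyl ether, COCCl
Why: Williamson-type O-alkylation of the sodium phenoxide installs the acetal that directs the later metalation, under acid-free conditions that the acid-sensitive chromene should tolerate.

**Step 4**
Reactants: 8 (4-hydroxyphenyl)acetic acid
Product: 10 {4-[(triisopropylsilyl)oxy]phenyl}acetic acid, via silyl ester 9 (not isolated)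
Conditions: TIPSCl (2.3 equiv), imidazole (5 equiv), DMF, rt; then AcOH/THF/H2O, rt
Reagents that add atoms: chlorotriisopropylsilane, CC(C)[Si](Cl)(C(C)C)C(C)C
Why: Silylation of both the phenol and the acid, followed by selective hydrolysis of the labile silyl ester in aqueous acetic acid, should leave the robust aryl TIPS ether.

**Step 5**
Reactants: 10 {4-[(triisopropylsilyl)oxy]phenyl}acetic acid
Product: 11 {4-[(triisopropylsilyl)oxy]phenyl}acetyl chloride
Conditions: (COCl)2 (1.3 equiv), DMF (cat.), CH2Cl2, 0 °C → rt; volatiles removed, used crude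
Reagents that add atoms: oxalyl chloride, O=C(Cl)C(Cl)=O
Why: Vilsmeier-type activation with oxalyl chloride/DMF converts the acid to the acid chloride under conditions an aryl TIPS ether tolerates.

**Step 6**
Reactants: 7 7-methoxy-5-(methoxymethoxy)-2,2-dimethyl-2H-chromene; 11 {4-[(triisopropylsilyl)oxy]phenyl}acetyl chloride (1.2 equiv)
Product: 14 1-[7-methoxy-5-(methoxymethoxy)-2,2-dimethyl-2H-chromen-6-yl]-2-{4-[(triisopropylsilyl)oxy]phenyl}ethan-1-one, via aryllithium 12 (not isolated), via arylzinc chloride 13 (not isolated)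
Conditions: n-BuLi (1.1 equiv), THF, 0 °C; ZnCl2 (1.2 equiv), 0 °C → rt; Pd(PPh3)4 (5 mol%), 11, rt
Reagents that add atoms: none
Why: Directed ortho-metalation should occur at C6, between the strongly coordinating OMOM and the OMe group (C8 lies between OMe and the hindered ring oxygen), and transmetalation to zinc followed by Negishi acylation under zerovalent palladium catalysis forms the aryl ketone without exposing the enolisable acid chloride to the basic aryllithium.

**Step 7**
Reactants: 14 1-[7-methoxy-5-(methoxymethoxy)-2,2-dimethyl-2H-chromen-6-yl]-2-{4-[(triisopropylsilyl)oxy]phenyl}ethan-1-one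
Product: 15 1-(5-hydroxy-7-methoxy-2,2-dimethyl-2H-chromen-6-yl)-2-{4-[(triisopropylsilyl)oxy]phenyl}ethan-1-one
Conditions: conc. HCl (cat.), MeOH/THF, rt
Reagents that add atoms: none
Why: Acid-catalysed acetal exchange with methanol removes the MOM group, which is unusually labile because the freed phenol is hydrogen-bonded to the ortho ketone, while the aryl TIPS ether should be stable to catalytic acid at room temperature.

**Step 8**
Reactants: 15 1-(5-hydroxy-7-methoxy-2,2-dimethyl-2H-chromen-6-yl)-2-{4-[(triisopropylsilyl)oxy]phenyl}ethan-1-one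
Product: 16 1-{7-methoxy-2,2-dimethyl-5-[(3-methylbut-2-en-1-yl)oxy]-2H-chromen-6-yl}-2-{4-[(triisopropylsilyl)oxy]phenyl}ethan-1-one
Conditions: prenyl bromide (1.5 equiv), K2CO3 (2 equiv), n-Bu4NI (cat.), acetone, reflux
Reagents that add atoms: 1-bromo-3-methylbut-2-ene, CC(C)=CCBr
Why: Williamson etherification of the only free phenol; carbonate should not appreciably deprotonate the benzylic ketone CH2, and the 4'-oxygen is blocked as its TIPS ether.

**Step 9**
Reactants: 16 1-{7-methoxy-2,2-dimethyl-5-[(3-methylbut-2-en-1-yl)oxy]-2H-chromen-6-yl}-2-{4-[(triisopropylsilyl)oxy]phenyl}ethan-1-one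
Product: 19 1-[5-hydroxy-7-methoxy-2,2-dimethyl-8-(3-methylbut-2-en-1-yl)-2H-chromen-6-yl]-2-{4-[(triisopropylsilyl)oxy]phenyl}ethan-1-one, via ortho-dienone 17 (not isolated), via para-dienone 18 (not isolated)
Conditions: PhNEt2, 190 °C, sealed tube, N2
Reagents that add atoms: none
Why: Tandem aromatic Claisen/Cope rearrangement (para-Claisen): both ortho carbons (C6 and C4a) are substituted, so the ortho-dienone cannot enolise and relays the allyl unit by a second [3,3] shift to C8, para to O5, where tautomerisation restores the phenol; two allylic inversions return the linear 3-methylbut-2-enyl group.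

**Step 10**
Reactants: 19 1-[5-hydroxy-7-methoxy-2,2-dimethyl-8-(3-methylbut-2-en-1-yl)-2H-chromen-6-yl]-2-{4-[(triisopropylsilyl)oxy]phenyl}ethan-1-one
Product: 20 1-[5-hydroxy-7-methoxy-2,2-dimethyl-8-(3-methylbut-2-en-1-yl)-2H-chromen-6-yl]-2-(4-hydroxyphenyl)ethan-1-one
Conditions: TBAF (1.1 equiv), AcOH (1.1 equiv), THF, 0 °C
Reagents that add atoms: none
Why: Fluoride-mediated desilylation, buffered with acetic acid so that neither the phenoxide nor the acidic benzylic ketone meets basic fluoride, frees the 4'-hydroxyl without touching the prenyl or chromene alkenes.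

**Compound list**
1 | 2,4,6-trihydroxybenzaldehyde | O=Cc1c(O)cc(O)cc1O | starting material
2 | 2,6-dihydroxy-4-methoxybenzaldehyde | COc1cc(O)c(C=O)c(O)c1 | intermediate
3 | (2-methylprop-1-en-1-yl)boronic acid | CC(C)=CB(O)O | starting material
4 | 2-[1-(dibenzylamino)-3-methylbut-2-en-1-yl]-5-methoxybenzene-1,3-diol (racemic, formed in the flask) | COc1cc(O)c(C(C=C(C)C)N(Cc2ccccc2)Cc2ccccc2)c(O)c1 | intermediate
5 | 5-hydroxy-3-methoxy-6-(3-methylbut-2-en-1-ylidene)cyclohexa-2,4-dien-1-one (formed in the flask) | O=C1C=C(OC)C=C(O)C1=CC=C(C)C | intermediate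
6 | 7-methoxy-2,2-dimethyl-2H-chromen-5-ol | COc1cc(O)c2C=CC(C)(C)Oc2c1 | intermediate
7 | 7-methoxy-5-(methoxymethoxy)-2,2-dimethyl-2H-chromene | COCOc1cc(OC)cc2OC(C)(C)C=Cc12 | intermediate
8 | (4-hydroxyphenyl)acetic acid | OC(=O)Cc1ccc(O)cc1 | starting material
9 | triisopropylsilyl {4-[(triisopropylsilyl)oxy]phenyl}acetate (formed in the flask) | CC(C)[Si](OC(=O)Cc1ccc(O[Si](C(C)C)(C(C)C)C(C)C)cc1)(C(C)C)C(C)C | intermediate
10 | {4-[(triisopropylsilyl)oxy]phenyl}acetic acid | CC(C)[Si](Oc1ccc(CC(O)=O)cc1)(C(C)C)C(C)C | intermediate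
11 | {4-[(triisopropylsilyl)oxy]phenyl}acetyl chloride | CC(C)[Si](Oc1ccc(CC(Cl)=O)cc1)(C(C)C)C(C)C | intermediate
12 | [7-methoxy-5-(methoxymethoxy)-2,2-dimethyl-2H-chromen-6-yl]lithium (formed in the flask) | [Li]c1c(OC)cc2OC(C)(C)C=Cc2c1OCOC | intermediate
13 | chloro[7-methoxy-5-(methoxymethoxy)-2,2-dimethyl-2H-chromen-6-yl]zinc (formed in the flask) | Cl[Zn]c1c(OC)cc2OC(C)(C)C=Cc2c1OCOC | intermediate
14 | 1-[7-methoxy-5-(methoxymethoxy)-2,2-dimethyl-2H-chromen-6-yl]-2-{4-[(triisopropylsilyl)oxy]phenyl}ethan-1-one | COCOc1c(C(=O)Cc2ccc(O[Si](C(C)C)(C(C)C)C(C)C)cc2)c(OC)cc2OC(C)(C)C=Cc12 | intermediate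
15 | 1-(5-hydroxy-7-methoxy-2,2-dimethyl-2H-chromen-6-yl)-2-{4-[(triisopropylsilyl)oxy]phenyl}ethan-1-one | COc1cc2OC(C)(C)C=Cc2c(O)c1C(=O)Cc1ccc(O[Si](C(C)C)(C(C)C)C(C)C)cc1 | intermediate
16 | 1-{7-methoxy-2,2-dimethyl-5-[(3-methylbut-2-en-1-yl)oxy]-2H-chromen-6-yl}-2-{4-[(triisopropylsilyl)oxy]phenyl}ethan-1-one | COc1cc2OC(C)(C)C=Cc2c(OCC=C(C)C)c1C(=O)Cc1ccc(O[Si](C(C)C)(C(C)C)C(C)C)cc1 | intermediate
17 | 7-methoxy-2,2-dimethyl-6-(2-methylbut-3-en-2-yl)-6-({4-[(triisopropylsilyl)oxy]phenyl}acetyl)-2H-chromen-5(6H)-one (racemic, formed in the flask) | COC1=CC2=C(C=CC(C)(C)O2)C(=O)C1(C(C)(C)C=C)C(=O)Cc1ccc(O[Si](C(C)C)(C(C)C)C(C)C)cc1 | intermediate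
18 | 7-methoxy-2,2-dimethyl-8-(3-methylbut-2-en-1-yl)-6-({4-[(triisopropylsilyl)oxy]phenyl}acetyl)-2H-chromen-5(8H)-one (racemic, formed in the flask) | COC1=C(C(=O)Cc2ccc(O[Si](C(C)C)(C(C)C)C(C)C)cc2)C(=O)C2=C(OC(C)(C)C=C2)C1CC=C(C)C | intermediate
19 | 1-[5-hydroxy-7-methoxy-2,2-dimethyl-8-(3-methylbut-2-en-1-yl)-2H-chromen-6-yl]-2-{4-[(triisopropylsilyl)oxy]phenyl}ethan-1-one | COc1c(CC=C(C)C)c2OC(C)(C)C=Cc2c(O)c1C(=O)Cc1ccc(O[Si](C(C)C)(C(C)C)C(C)C)cc1 | intermediate
20 | 1-[5-hydroxy-7-methoxy-2,2-dimethyl-8-(3-methylbut-2-en-1-yl)-2H-chromen-6-yl]-2-(4-hydroxyphenyl)ethan-1-one | COc1c(CC=C(C)C)c2OC(C)(C)C=Cc2c(O)c1C(=O)Cc1ccc(O)cc1 | target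

**Summary**
Total step count: 10. Longest linear sequence: 8 (steps 1, 2, 3, 6, 7, 8, 9, 10); steps 4 and 5 prepare the acid chloride.

Steps most likely to fail:

1. Step 9. The first [3,3] shift must attack a fully substituted ortho carbon, and the congested ortho-dienone may lose the allyl unit or shift its acyl group faster than it undergoes the second [3,3] shift. The fallback sets out from 15. Para-iodination of the phenol with N-iodosuccinimide (CH2Cl2, 0 °C) should give 1-(5-hydroxy-8-iodo-7-methoxy-2,2-dimethyl-2H-chromen-6-yl)-2-{4-[(triisopropylsilyl)oxy]phenyl}ethan-1-one F3, C8 being the only unsubstituted carbon of ring A. Stille coupling with tributyl(3-methylbut-2-en-1-yl)stannane (Pd(PPh3)4, DMF, 90 °C) then comes back to the route at 19; steps 8 and 9 are skipped.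

2. Step 6. Metalation may be incomplete or partly at C8, the acid chloride may be deprotonated at its benzylic CH2 (ketene formation) instead of acylating, and the Lewis acidic zinc salt may cause premature loss of the acetal. The fallback sets out from 7. The aryllithium 12 is quenched with N-methoxy-N-methylacetamide, which has no acidic benzylic hydrogen, to give 1-[7-methoxy-5-(methoxymethoxy)-2,2-dimethyl-2H-chromen-6-yl]ethan-1-one F2. A palladium-catalysed ketone α-arylation with (4-bromophenoxy)triisopropylsilane (Pd2(dba)3, Xantphos, K3PO4, toluene, 80 °C) then forms the CH2–aryl bond instead of the aryl–acyl bond and comes back to the route at 14.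

3. Step 2. Iminium formation at the electron-rich, hydrogen-bonded formyl group may be slow, so that protodeboronation of the alkenylboronic acid and oligomerisation of the electron-rich chromenol compete. The fallback sets out from 2. Addition of excess 2-methylprop-1-en-1-ylmagnesium bromide (4 equiv, THF, 0 °C → rt; two equivalents are consumed by the phenols) should give 2-(1-hydroxy-3-methylbut-2-en-1-yl)-5-methoxybenzene-1,3-diol F1. Gentle warming with PPTS (toluene, 60 °C) should dehydrate it to the same ortho-quinone methide 5, which closes and comes back to the route at 6.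

**Further compounds**
F1 | step 2 | 2-(1-hydroxy-3-methylbut-2-en-1-yl)-5-methoxybenzene-1,3-diol | COc1cc(O)c(C(O)C=C(C)C)c(O)c1
F2 | step 6 | 1-[7-methoxy-5-(methoxymethoxy)-2,2-dimethyl-2H-chromen-6-yl]ethan-1-one | COCOc1c(C(C)=O)c(OC)cc2OC(C)(C)C=Cc12
F3 | step 9 | 1-(5-hydroxy-8-iodo-7-methoxy-2,2-dimethyl-2H-chromen-6-yl)-2-{4-[(triisopropylsilyl)oxy]phenyl}ethan-1-one | COc1c(I)c2OC(C)(C)C=Cc2c(O)c1C(=O)Cc1ccc(O[Si](C(C)C)(C(C)C)C(C)C)cc1
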